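- If solid plus product falls short of the charge, the gap is dissolved solid electrophile waiting to react, so I count its pseudo-first-order lifetime.

| setting | south | flask |
|---|---|---|
| solid electrophile | 0.37 M | 0.37 M |
| free base | 0.37 M | 0.370 M |
| protonated nucleophile | 0.55 M | 0.370 M |
| remark | run made earlier |  |
| time |  | 2.5 h |

south run (percent of the solid electrophile charged)

| time / min | solid electrophile / % | product / % |
|---|---|---|
| 4.00 | 93.8 | 3.0 |
| 10.0 | 84.6 | 11.2 |
| 20.0 | 69.8 | 24.0 |
| 30.0 | 56.1 | 36.4 |

(standard deviation of a reading: 0.3 percentage points)

- part of the solid electrophile that has reacted (what has only dissolved counts as not reacted) at 2.5 h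
- share of free nucleophile in free nucleophile and protonated nucleophile together, at 2.5 h

- First way: between the last two south readings the gap averages 6.85%. Dividing it by the speed of the product gives the lifetime of the dissolved pool, 5.52 min.
- Second way: I ask how long the product trails the solid's consumption. That shift rests on the speed of the solid instead, and it gives 5.47 min. The two agree, but both rest on the same gap, so the match tests only the choice of speed. I keep the first figure as a reading of the south lifetime.
- The south solid falls steadily and extrapolates to zero at 69.0 min. I assume the same for this flask, which leaves 81.0 min.
- This flask has less protonated nucleophile than the south run, so I do not carry the south lifetime over unchanged. I take [nucleophile] to follow protonated nucleophile left over protonated nucleophile used. With a quarter of the charge unreacted, that stretches the lifetime to 65.0 min.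
- Starting from that quarter, the remaining time is 1.25 lifetimes, so my own figure for c is 92.8%.
- The forecast says 82% and 2%, reasoning “so free nucleophile collapses”. Its c is lower than mine.

    nucleophile + acid set free ⇌ protonated nucleophile, settled at all times (K = 840 M⁻¹)
    electrophile + nucleophile → acid set free + product (k = 7.80 M⁻¹ min⁻¹)
    nucleophile + acid set free ⇌ idle adduct, settled at all times (K = 270 M⁻¹)
    solid electrophile ⇌ electrophile, rate k4*(cs4 - [electrophile]) while solid is left; crystals form when [electrophile] > cs4 (solubility = 0.160 M, k = 0.0380 min⁻¹)
    acid set free → by-product carried off (k = 0.110 min⁻¹)
    acid set free + free base ⇌ salt of the base (K = 330 M⁻¹, k = 3.20 M⁻¹ min⁻¹)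

- This flask gives 91.2%, above the forecast and below my figure, and a free share of 7.46%. At 2.50 h this flask holds 0.00188 M of nucleophile, a lifetime of 68.1 min, which is 12.3 times the south lifetime. The neighbour flask with 0.93 M of protonated nucleophile holds 0.0434 M of nucleophile at that time. Its lifetime is 2.96 min, so my 81.0 min would count 27.4 lifetimes, and its c is >99.9%.

(The runs stem from a simulated flask on assumed constants; scatter was added.)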